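Remarks on the chemistry: locants C1–C24 are those of the target (C1 lactone carbonyl, C2 quaternary carbinol, C3–C24 round the carbocycle), not IUPAC locants of the intermediates. In the hydrolytic kinetic resolutions the (S,S) cobalt salen catalyst is taken as the enantiomer that leaves (S)-configured alkyl oxiranes unhydrolysed. The lactone 30 and the acetonide 41 are taken as purchasable chiral-pool materials.

## Analysis of the target

Target 59 is a carbocycle of 23 carbons (C2–C24) bridged three times. A tetrahydropyran links C5 and C9 through oxygen, a tetrahydrofuran links C17 and C20, and a γ-lactone (C1 carbonyl, ring oxygen on C23) shares the C2–C24 bond with the large ring. Counted through the two ether oxygens the smallest macrocycle has 20 members. There are twelve stereocentres (2S, 3R, 5R, 7S, 9R, 11R, 17R, 18R, 20R, 21R, 23R, 24S) and an (E,E)-diene at C12–C15. The tetrahydropyran carries its C5, C7 and C9 substituents all cis (all equatorial). The tetrahydrofuran is all-cis (C16, the C18 methyl and C21 on one face) and C21 is threo to C20. On the lactone the C2 hydroxyl, the C24 butanoate and C22 share one face while C3 lies on the other, the pattern of a 2-C-branched D-lyxono-1,4-lactone. The sensitive points are the two butanoates beside a free tertiary C2 hydroxyl and free C7 and C21 hydroxyls, the β-acyloxy lactone (elimination under base) and the diene (no hydrogenation, limited acid and oxidant tolerance). The hard problems are the quaternary C2, telling five hydroxyls apart, and closing a large ring that contains the diene. The strategy rests on C5–C9: C7 is a carbinol between the methylenes C6 and C8 and the oxygenated carbons C5 and C9, so C7 is the central acyl-anion carbon of a 1,5-dioxygenated unit.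

## Retrosynthetic reasoning

Final unmasking. The free C7 and C21 hydroxyls of 59 are carried as tert-butyldiphenylsilyl ethers in 58. These survive acid, base and metathesis and come off with fluoride without touching the butanoates.

Ring closure at C14=C15. The macrocycle 58 is opened at C14=C15 to the seco compound 57, which bears a terminal diene on the western end and an allyl group on the eastern end. This bond carries no stereocentre, both alkenes are simple to install, and the C11 methyl branch shields the internal C12=C13 alkene from the catalyst. The forward ring-closing metathesis has to give the E alkene and leave C12=C13 alone.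

Butanoates and the lactone diol. The two esters of 57 come from triol 56, in which the tertiary C2 hydroxyl is the least reactive. Triol 56 comes from the acetonide 55. The acetonide ties O2 to O24 and is what controls C2 in the next disconnection.

C2–C3. Cutting this bond gives the western aldehyde 29 and the eastern lactone acetonide 51. In the enolate of 51 the dioxolane must stay cis-fused, so C3 can only enter on the convex face, which is the target configuration at C2. The C3 carbinol is not trusted to the aldol: the adduct 53 is oxidised to ketone 54 and C3 is set by oxazaborolidine-catalysed reduction to 55.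

Western end groups. Aldehyde 29 goes back through alcohol 28 and diene 27 to enal 26, aldehyde 24 and the prenyl-terminated tetrahydropyran 22. The trisubstituted alkene of 22 is a masked C14 aldehyde, and C12=C13 is introduced by dehydrogenating that aldehyde.

Tetrahydropyran. The equatorial C7 silyl ether of 22 comes from ketone 20 by axial hydride delivery (21), and 20 from the spiro dithiane 19. Ring oxygen to C9 is cut next: 19 arises from mesylate 17 by displacement at C9 with the C5 oxygen, so the open-chain precursor 16 has C9 in the inverted configuration, a free C9 hydroxyl and a silyl ether on C5.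

Key disconnection. Compound 16 is cut at C6–C7 and C7–C8 into the silyl dithiane 12, epoxide 6 (C3–C6) and epoxide 9 (C8–C14). The forward reaction must open each epoxide at its CH2 terminus in a fixed order and move silicon from carbon to the C5 oxygen in between. That delivers exactly the protecting-group pattern needed for the cyclisation.

Three small precursors. Epoxide 6 comes from the ether 4 (from 1 and 2) by epoxidation to 5 and resolution. Epoxide 9 comes from (S)-citronellal 7, which supplies C11, by ylide methylenation to 8 and resolution. The dithiane 12 comes from 1,3-dithiane 10.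

Eastern lactone. Compound 51 is traced through 50 and triol 47 to diol 46 and aldol 45. The C21–C22 bond is cut to the tetrahydrofuran aldehyde 40 and the enol silane 44. Chelation by the ring oxygen sets C21, and the C21 hydroxyl then directs the reduction that sets C23.

Tetrahydrofuran. Aldehyde 40 comes from 38, whose C17 allyl group is installed by hydroboration of the exocyclic enol ether 36 and cross-coupling. Boron adds anti to the C18 methyl and the C20 side chain, which makes the ring all-cis. Enol ether 36 comes from the cis lactone 35, made from the chiral-pool lactone 30 via 31 and 33.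

Enol silane. Compound 44 comes from methyl ketone 43, which is made from lactol 42 and thus from D-erythronolactone acetonide 41. This material already holds C24 and the cis diol pattern.

## Alternatives that were turned down

Alternative 1: The ring is cut at C14–C15 as a triple bond. In the forward sense the alkylidyne complex (4-MeOC6H4)C≡Mo(OSiPh3)3 A2 (hexavalent molybdenum) would join two methyl-capped alkyne termini and close the macrocyclic 1,3-enyne A1; a trans-selective hydrometalation and protodemetalation would then give the (E,E)-diene. In its favour, alkyne metathesis ignores alkenes, has no E/Z question at the closing event, and tolerates the esters and silyl ethers of A1. On this point it is stronger than the olefin metathesis used for 57 to 58. Against it, the key step creates no stereocentre, it needs two methyl alkynes to be built in, and it needs two further steps on the complete macrocycle whose regiochemistry on a conjugated enyne is not secure. It also says nothing about how the twelve stereocentres are assembled. The chosen strategy puts its key step where the skeleton is built: two C–C bonds and the full C3–C14 chain with C5 and C9 fixed in one flask from three small precursors.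

Alternative 2: The tetrahydrofuran is cut at O–C17 and C20–H. In the forward sense Et3SiOTf A4 would activate a β-lactone, the C20 ketone oxygen would displace the C17–O bond with inversion, and Et3SiH A5 would reduce the resulting oxocarbenium ion to the all-cis tetrahydrofuran acetic acid A3. In its favour, C17 is set stereospecifically and C20 by a well-behaved reduction. As a route to the ring this is at least as secure as the hydroboration and coupling used for 36 to 38. Against it, A3 covers only C15–C24. The keto-β-lactone needs its own asymmetric synthesis. The C21 benzyl ether cannot be removed by hydrogenolysis once the diene is present. The acid carbon C15 and the terminal vinyl group must still be turned into the diene terminus and the branched lactone. The chosen strategy spends its key step on the western half, where three of the four C–C bonds between C5 and C9 and the whole ring pattern follow from one operation.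

Alternative 3: The tetrahydropyran is cut at O–C9 and C8–C9 together with the macrocycle. In the forward sense trifluoroacetic acid A7 would condense a C5 homoallylic alcohol with a C9 aldehyde, the C7=C8 alkene would trap the oxocarbenium ion, and trifluoroacetate would be captured at C7 to give the macrocyclic ester A6. This is the most step-economic of the four: one step forms a ring, the macrocycle and two stereocentres (C7, C9), and the chair transition state favours the all-cis ring. On step count it beats the chosen route. Against it, the whole functional array (two butanoates, tertiary alcohol, lactone, silyl ether, diene) must pass through strong acid at the last C–C bond-forming step. The oxocarbenium ion sits three bonds from the diene, so oxonia-Cope scrambling and cation–alkene side reactions compete. The macrocyclic version depends on a conformational bias that cannot be predicted here. The chosen strategy makes the tetrahydropyran early on simple material and sets C9 by a displacement whose stereochemical outcome is fixed.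

Key step: step 7

## Route

Step 1
Reactants: 1 but-3-en-1-ol; 2 4-methoxybenzyl chloride
Product: 4 1-[(but-3-en-1-yloxy)methyl]-4-methoxybenzene, via sodium but-3-en-1-olate 3 (not isolated)
Conditions: NaH, THF, 0 °C; then 2, Bu4NI (cat.), rt
Reagents that add atoms: none
Why: Williamson ether synthesis of a primary alkoxide with a benzylic chloride; no stereocentre is involved.

Step 2
Reactants: 4 1-[(but-3-en-1-yloxy)methyl]-4-methoxybenzene
Product: 5 racemic 2-{2-[(4-methoxybenzyl)oxy]ethyl}oxirane
Conditions: mCPBA, NaHCO3, CH2Cl2, 0 °C → rt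
Reagents that add atoms: 3-chloroperoxybenzoic acid, OOC(=O)c1cccc(Cl)c1
Why: Prilezhaev epoxidation of a terminal alkene; the buffer protects the acid-sensitive benzylic ether.

Step 3
Reactants: 5 racemic 2-{2-[(4-methoxybenzyl)oxy]ethyl}oxirane
Product: 6 epoxide A (2S)-2-{2-[(4-methoxybenzyl)oxy]ethyl}oxirane
Conditions: (S,S)-(salen)Co(OAc) (0.5 mol%; salen = N,N′-bis(3,5-di-tert-butylsalicylidene)cyclohexane-1,2-diamine dianion, trivalent cobalt), H2O (0.55 equiv), THF, 0 °C → rt
Reagents that add atoms: none
Why: Hydrolytic kinetic resolution; the catalyst hydrates the (R)-oxirane at its terminal carbon and leaves the (S)-oxirane, whose stereocentre becomes C5; the polar diol is separated by chromatography.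

Step 4
Reactants: 7 (S)-citronellal
Product: 8 2-[(2S)-2,6-dimethylhept-5-en-1-yl]oxirane (both oxirane epimers)
Conditions: Me3S+ I−, n-BuLi, THF, −10 °C; then 7, −10 °C → rt
Reagents that add atoms: trimethylsulfonium iodide, C[S+](C)C.[I-]
Why: Corey–Chaykovsky methylenation of the aldehyde gives the terminal epoxide and leaves the trisubstituted alkene untouched; C11 comes from citronellal, and the new oxirane centre is expected as a near-equal mixture.

Step 5
Reactants: 8 2-[(2S)-2,6-dimethylhept-5-en-1-yl]oxirane (both oxirane epimers)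
Product: 9 epoxide B (2S)-2-[(2S)-2,6-dimethylhept-5-en-1-yl]oxirane
Conditions: (S,S)-(salen)Co(OAc) (1 mol%, trivalent cobalt), H2O (0.55 equiv), THF, 0 °C → rt
Reagents that add atoms: none
Why: Hydrolytic kinetic resolution of the epimer mixture; the catalyst reads only the oxirane centre, so the (S)-oxirane (C9, opposite to the target because it is inverted in step 9) should be recovered and the epimer removed as its diol.

Step 6
Reactants: 10 1,3-dithiane
Product: 12 2-(tert-butyldimethylsilyl)-1,3-dithiane, via 2-lithio-1,3-dithiane 11 (not isolated)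
Conditions: n-BuLi, THF, −30 °C; then TBSCl, −78 °C → rt
Reagents that add atoms: tert-butyldimethylsilyl chloride, CC(C)(C)[Si](C)(C)Cl
Why: Corey–Seebach lithiation of the dithiane and C-silylation; no stereocentre is formed.

Step 7
Reactants: 12 2-(tert-butyldimethylsilyl)-1,3-dithiane; 6 epoxide A; 9 epoxide B
Product: 16 (2S,4S)-1-{2-[(2S)-2-(tert-butyldimethylsilyloxy)-4-(4-methoxybenzyloxy)butyl]-1,3-dithian-2-yl}-4,8-dimethylnon-7-en-2-ol, via lithiated silyl dithiane 13 (not isolated), via C5 lithium alkoxide 14 (not isolated), via Brook-rearranged C7 lithio dithiane 15 (not isolated)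
Conditions: t-BuLi, Et2O, −78 → −45 °C; 6, Et2O, −78 → −25 °C; then 9, HMPA/Et2O, −78 °C → rt; aq. NH4Cl
Reagents that add atoms: none
Why: tert-Butyllithium deprotonates 12 to 13, which opens epoxide 6 at its unsubstituted carbon C6 to give alkoxide 14 (C6–C7 bond). In diethyl ether the lithium alkoxide is tightly aggregated and silicon stays on carbon, so no second carbanion exists while 6 is being consumed. Adding HMPA with epoxide 9 triggers the 1,4-Brook shift of the silyl group from C7 to the C5 oxygen and unveils the dithiane anion 15, which opens 9 at C8 (C7–C8 bond). The closest known reaction type is the multicomponent dithiane linchpin coupling by anion relay through a 1,4-Brook rearrangement. No ring is closed and no stereocentre is created; C5 and C9 are carried in unchanged from 6 and 9 because each SN2 opening occurs at CH2. The step needs regioselective opening at the terminal carbons, secured by the steric preference of the bulky dithiane anion, and a strict order of addition, secured by the solvent gate on the Brook shift. The outcome is differentiated by design: C5 leaves as a silyl ether and C9 as a free alcohol, ready for activation. C7 stays at the ketone oxidation level inside the dithiane.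

Step 8
Reactants: 16 linchpin product (C5 silyl ether; C9 alcohol)
Product: 17 C9 methanesulfonate of 16
Conditions: MsCl, Et3N, CH2Cl2, 0 °C
Reagents that add atoms: methanesulfonyl chloride, CS(=O)(=O)Cl
Why: Sulfonylation of the only free hydroxyl with retention at C9; the dithiane sulfurs cannot reach C9 through a favourable ring size.

Step 9
Reactants: 17 C9 methanesulfonate of 16
Product: 19 (8S,10R)-10-[(2S)-2,6-dimethylhept-5-en-1-yl]-8-[2-(4-methoxybenzyloxy)ethyl]-9-oxa-1,5-dithiaspiro[5.5]undecane, via C5 alkoxide C9 mesylate 18 (not isolated)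
Conditions: TBAF, THF, rt → 50 °C
Reagents that add atoms: none
Why: Fluoride removes the C5 silyl group and the resulting alkoxide displaces the C9 mesylate in a 6-exo-tet Williamson cyclisation, helped by the gem-disubstituted C7; inversion at C9 converts the (S)-carbinol into the 2,6-cis tetrahydropyran.

Step 10
Reactants: 19 spiro dithiane tetrahydropyran
Product: 20 (2S,6R)-6-[(2S)-2,6-dimethylhept-5-en-1-yl]-2-[2-(4-methoxybenzyloxy)ethyl]oxan-4-one
Conditions: MeI, CaCO3, MeCN/H2O 9:1, 45 °C
Reagents that add atoms: water, O
Why: Alkylative hydrolysis of the dithiane (S-methylation, then hydrolysis of the sulfonium) under buffered conditions that spare the alkene and the benzylic ether; mercury salts are avoided because of the trisubstituted alkene.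

Step 11
Reactants: 20 tetrahydropyran-4-one
Product: 21 (2S,4S,6R)-6-[(2S)-2,6-dimethylhept-5-en-1-yl]-2-[2-(4-methoxybenzyloxy)ethyl]oxan-4-ol (all-cis)
Conditions: NaBH4, MeOH, −40 °C
Reagents that add atoms: none
Why: The small hydride attacks the chair ketone axially, so the C7 hydroxyl should end up equatorial and cis to both ring substituents.

Step 12
Reactants: 21 all-cis oxan-4-ol
Product: 22 C7 tert-butyldiphenylsilyl ether of 21
Conditions: TBDPSCl, imidazole, DMF, rt
Reagents that add atoms: tert-butyldiphenylsilyl chloride, CC(C)(C)[Si](Cl)(c1ccccc1)c1ccccc1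
Why: Silylation of an unhindered equatorial alcohol; this ether is chosen because it has to outlast the acidic acetonide cleavage of step 37.

Step 13
Reactants: 22 C7 silyl ether
Product: 24 C14 aldehyde (22 with the C14=C(CH3)2 alkene cut to CHO), via vicinal diol 23 (not isolated)
Conditions: OsO4 (2 mol%), NaIO4, 2,6-lutidine, dioxane/H2O 3:1, rt
Reagents that add atoms: osmium tetroxide, O=[Os](=O)(=O)=O (oxygen carrier, reoxidised by sodium periodate, [Na+].[O-]I(=O)(=O)=O)
Why: Lemieux–Johnson cleavage of the only alkene; it is used in place of ozone to protect the electron-rich benzylic ether, and the lutidine suppresses over-oxidation.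

Step 14
Reactants: 24 C14 aldehyde
Product: 25 C14 triethylsilyl enol ether (E/Z mixture at C13=C14)
Conditions: TESOTf, Et3N, CH2Cl2, 0 °C → rt
Reagents that add atoms: triethylsilyl trifluoromethanesulfonate, CC[Si](CC)(CC)OS(=O)(=O)C(F)(F)F
Why: Soft enolisation of the aldehyde; the enol ether geometry is irrelevant because both isomers give the same enal.

Step 15
Reactants: 25 triethylsilyl enol ether
Product: 26 (E)-enal (C12=C13, C14 aldehyde)
Conditions: Pd(OAc)2 (1.05 equiv), MeCN, rt
Reagents that add atoms: none
Why: Saegusa–Ito oxidation: the oxa-π-allyl complex of divalent palladium undergoes β-hydride elimination toward C12 and gives the conjugated E-enal; C11 is not touched.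

Step 16
Reactants: 26 (E)-enal
Product: 27 terminal (E)-diene (C12=C13, C14=CH2)
Conditions: Ph3PCH3Br, KN(SiMe3)2, THF, 0 °C; then 26, −78 → 0 °C
Reagents that add atoms: methyltriphenylphosphonium bromide, C[P+](c1ccccc1)(c1ccccc1)c1ccccc1.[Br-]
Why: Wittig methylenation by 1,2-addition to the enal; the existing E alkene is retained.

Step 17
Reactants: 27 terminal diene
Product: 28 C3 primary alcohol
Conditions: DDQ, CH2Cl2/pH 7 buffer 10:1, 0 °C
Reagents that add atoms: none
Why: Oxidative cleavage of the 4-methoxybenzyl ether by hydride abstraction; it is run cold and buffered, conditions under which simple terminal dienes are known to survive.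

Step 18
Reactants: 28 C3 primary alcohol
Product: 29 western aldehyde (C3 CHO; C7 silyl ether; C11–C14 diene)
Conditions: Dess–Martin periodinane, NaHCO3, CH2Cl2, 0 °C → rt
Reagents that add atoms: none
Why: Mild buffered oxidation gives the β-alkoxy aldehyde without elimination of the ring oxygen; the product is used directly.

Step 19
Reactants: 30 (5R)-5-(hydroxymethyl)oxolan-2-one
Product: 31 (5R)-5-[(tert-butyldiphenylsilyloxy)methyl]oxolan-2-one
Conditions: TBDPSCl, imidazole, CH2Cl2, rt
Reagents that add atoms: tert-butyldiphenylsilyl chloride, CC(C)(C)[Si](Cl)(c1ccccc1)c1ccccc1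
Why: Silylation of the primary alcohol; the bulky group later directs both enolate reactions. The stereocentre is C20.

Step 20
Reactants: 31 silyl-protected lactone
Product: 33 (3S,5R)-5-[(tert-butyldiphenylsilyloxy)methyl]-3-methyloxolan-2-one (trans), via lithium enolate 32 (not isolated)
Conditions: LiN(iPr)2, THF, −78 °C; then MeI, −78 → −40 °C
Reagents that add atoms: iodomethane, CI
Why: Enolate alkylation; iodomethane approaches anti to the C20 side chain and should give mainly the trans lactone, which only serves to introduce the C18 methyl carbon.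

Step 21
Reactants: 33 trans methyl lactone
Product: 35 (3R,5R)-5-[(tert-butyldiphenylsilyloxy)methyl]-3-methyloxolan-2-one (cis), via lithium enolate 34 (not isolated)
Conditions: LiN(iPr)2, THF, −78 °C; then 2,6-di-tert-butyl-4-methylphenol, −78 °C
Reagents that add atoms: none
Why: Kinetic protonation of the planar enolate by a bulky acid from the face opposite the C20 side chain pushes the methyl group cis to that chain and sets C18.

Step 22
Reactants: 35 cis methyl lactone
Product: 36 tert-butyl{[(2R,4R)-4-methyl-5-methylideneoxolan-2-yl]methoxy}diphenylsilane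
Conditions: Cp2TiMe2, toluene, 70 °C, dark
Reagents that add atoms: dimethyltitanocene, [Ti+4].[CH3-].[CH3-].c1cc[cH-]c1.c1cc[cH-]c1
Why: Petasis methylenation of the lactone carbonyl under non-basic conditions, so the α-stereocentre C18 should not epimerise; the acid-labile enol ether is used at once.

Step 23
Reactants: 36 exocyclic enol ether
Product: 38 tert-butyl{[(2R,4R,5R)-4-methyl-5-(prop-2-en-1-yl)oxolan-2-yl]methoxy}diphenylsilane, via B-alkyl-9-BBN 37 (not isolated)
Conditions: 9-BBN-H, THF, rt; then aq. Cs2CO3, vinyl bromide, PdCl2(dppf) (5 mol%; dppf = 1,1′-bis(diphenylphosphino)ferrocene), AsPh3, DMF, rt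
Reagents that add atoms: vinyl bromide, C=CBr
Why: Hydroboration places boron on the exocyclic CH2 (C16) and delivers hydrogen to C17 from the face opposite the C18 methyl and the C20 side chain, so C16 ends cis to both; the B-alkyl Suzuki–Miyaura coupling with the vinyl halide then gives the allyl group with C17 fixed.

Step 24
Reactants: 38 allyl tetrahydrofuran silyl ether
Product: 39 [(2R,4R,5R)-4-methyl-5-(prop-2-en-1-yl)oxolan-2-yl]methanol
Conditions: TBAF, THF, rt
Reagents that add atoms: none
Why: Fluoride cleavage of the primary silyl ether; nothing else in the molecule reacts.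

Step 25
Reactants: 39 tetrahydrofuran methanol
Product: 40 (2R,4R,5R)-4-methyl-5-(prop-2-en-1-yl)oxolane-2-carbaldehyde
Conditions: Dess–Martin periodinane, NaHCO3, CH2Cl2, 0 °C
Reagents that add atoms: none
Why: Buffered oxidation gives the α-alkoxy aldehyde without epimerising C20; it is used crude in step 29.

Step 26
Reactants: 41 2,3-O-isopropylidene-D-erythronolactone
Product: 42 1-deoxy-3,4-O-isopropylidene-D-erythro-pent-2-ulofuranose (hemiketal, both anomers)
Conditions: MeLi, THF, −78 °C; aq. NH4Cl
Reagents that add atoms: methyllithium, [Li]C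
Why: Single addition of the alkyllithium to the lactone; the cyclic tetrahedral intermediate is stable at low temperature, so the methyl carbon (C22) is added once and the dioxolane centres (C24, C2) are untouched.

Step 27
Reactants: 42 methyl hemiketal
Product: 43 1-[(4R,5R)-5-{[tert-butyl(dimethyl)silyloxy]methyl}-2,2-dimethyl-1,3-dioxolan-4-yl]ethan-1-one
Conditions: TBSCl, imidazole, DMF, rt
Reagents that add atoms: tert-butyldimethylsilyl chloride, CC(C)(C)[Si](C)(C)Cl
Why: The primary hydroxyl of the open-chain hydroxy ketone is silylated faster than the tertiary hemiketal hydroxyl, which drains the ring–chain equilibrium toward the methyl ketone.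

Step 28
Reactants: 43 methyl ketone
Product: 44 trimethylsilyl enol ether of 43 (terminal C22=C23)
Conditions: LiN(SiMe3)2, TMSCl, THF, −78 °C
Reagents that add atoms: chlorotrimethylsilane, C[Si](C)(C)Cl
Why: Kinetic deprotonation with internal silyl quench takes the methyl proton and not the dioxolane methine, whose enolate would expel the β-alkoxide.

Step 29
Reactants: 40 tetrahydrofuran aldehyde; 44 enol silane
Product: 45 β-hydroxy ketone (C21 R carbinol; C23 ketone; C1 silyl ether)
Conditions: MgBr2·OEt2, CH2Cl2, −78 → −30 °C; dil. HCl work-up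
Reagents that add atoms: none
Why: Chelation-controlled Mukaiyama aldol: magnesium bridges the aldehyde and ring oxygens and the enol silane attacks from the side of the C20 hydrogen, which gives the threo (C20/C21 syn) adduct with the target configuration at C21.

Step 30
Reactants: 45 β-hydroxy ketone
Product: 46 1,3-anti diol (C21 and C23 carbinols)
Conditions: Me4NBH(OAc)3, MeCN/AcOH 1:1, −30 °C
Reagents that add atoms: none
Why: Evans–Saksena reduction: the C21 hydroxyl binds boron and delivers hydride intramolecularly through a chair, giving the 1,3-anti diol and thus C23; Felkin–Anh control by the C24 oxygen points the same way.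

Step 31
Reactants: 46 anti diol
Product: 47 triol (C1, C21 and C23 hydroxyls)
Conditions: TBAF, THF, 0 °C
Reagents that add atoms: none
Why: Fluoride cleavage of the only silyl ether; the acetonide is stable to these conditions.

Step 32
Reactants: 47 triol
Product: 50 hydroxy lactone (C21 hydroxyl; C2/C24 acetonide), via hydroxy aldehyde 48 (not isolated), via lactol 49 (not isolated)
Conditions: TEMPO (20 mol%), PhI(OAc)2, CH2Cl2, rt
Reagents that add atoms: none
Why: Oxoammonium oxidation selects the primary alcohol; the aldehyde is trapped by the C23 hydroxyl as a five-membered lactol (the C21 hydroxyl would have to form a seven-membered ring) and this is oxidised on to the γ-lactone, cis-fused to the dioxolane.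

Step 33
Reactants: 50 hydroxy lactone
Product: 51 (3aS,6R,6aS)-6-{(2R)-2-(tert-butyldiphenylsilyloxy)-2-[(2R,4R,5R)-4-methyl-5-(prop-2-en-1-yl)oxolan-2-yl]ethyl}-2,2-dimethyldihydrofuro[3,4-d][1,3]dioxol-4(3aH)-one
Conditions: TBDPSCl, imidazole, DMAP (cat.), DMF, 40 °C
Reagents that add atoms: tert-butyldiphenylsilyl chloride, CC(C)(C)[Si](Cl)(c1ccccc1)c1ccccc1
Why: Silylation of the one remaining hydroxyl (C21) with the same acid-stable group as on C7, so that both can be removed together at the end.

Step 34
Reactants: 51 eastern lactone acetonide; 29 western aldehyde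
Product: 53 aldol adduct (C2–C3 bond; both C3 epimers), via lithium enolate 52 (not isolated)
Conditions: LiN(iPr)2, THF, −78 °C; then 29, −78 °C; AcOH quench
Reagents that add atoms: none
Why: Lithium enolate aldol of a cis-fused dioxolane lactone, a known class in which the enolate survives at low temperature because the β-oxygen is held in the ring; the aldehyde can only add on the convex face, which sets C2, while the C3 carbinol is left uncontrolled and corrected in steps 35 and 36.

Step 35
Reactants: 53 aldol adduct
Product: 54 C3 ketone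
Conditions: Dess–Martin periodinane, NaHCO3, CH2Cl2, rt
Reagents that add atoms: none
Why: Both C3 epimers converge on one β-keto lactone; C2 is quaternary and cannot enolise, and the neutral oxidant avoids retro-Claisen cleavage.

Step 36
Reactants: 54 C3 ketone
Product: 55 (3R)-alcohol (C2/C24 acetonide)
Conditions: (S)-2-methyl-CBS-oxazaborolidine (0.5 equiv), catecholborane, toluene, −78 °C
Reagents that add atoms: none
Why: Corey–Bakshi–Shibata reduction: the catalyst distinguishes the quaternary C2 (large) from the C4 methylene (small) and the (S)-catalyst should deliver the (R)-carbinol; catecholborane is chosen because it does not hydroborate the diene or the allyl group at this temperature.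

Step 37
Reactants: 55 (3R)-alcohol acetonide
Product: 56 triol (C2, C3 and C24 hydroxyls)
Conditions: TFA/H2O 9:1, CH2Cl2, 0 °C
Reagents that add atoms: none
Why: Acid hydrolysis of the isopropylidene ketal; the two secondary tert-butyldiphenylsilyl ethers are stable to brief aqueous acid and the lactone ring is retained.

Step 38
Reactants: 56 triol
Product: 57 3,24-dibutanoate (free tertiary C2 hydroxyl)
Conditions: (PrCO)2O, DMAP, pyridine, CH2Cl2, 0 °C → rt
Reagents that add atoms: butanoic anhydride, CCCC(=O)OC(=O)CCC
Why: Nucleophile-catalysed acylation of the two secondary alcohols; the tertiary C2 hydroxyl α to the lactone carbonyl is far slower and should remain free under controlled stoichiometry.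

Step 39
Reactants: 57 seco dibutanoate
Product: 58 macrocycle (C7 and C21 tert-butyldiphenylsilyl ethers)
Conditions: second-generation Grubbs catalyst (H2IMes)(PCy3)Cl2Ru=CHPh (10 mol%), CH2Cl2 (0.5 mM), 40 °C
Reagents that add atoms: none
Why: Ring-closing metathesis between the allyl group and the terminal alkene of the diene forms C14=C15; the catalyst loads on the unhindered allyl group, the C11 methyl shields C12=C13 from ring-contracting attack, and the large ring should favour the E alkene.

Step 40
Reactants: 58 bis-silyl macrocycle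
Product: 59 target CNP0255197.4
Conditions: HF·pyridine, pyridine, THF, 0 °C → rt
Reagents that add atoms: none
Why: Buffered fluoride cleavage of both silyl ethers under non-basic conditions, so that neither butanoate migrates to the C2 hydroxyl and the lactone is not opened.

## Compound list

1 | but-3-en-1-ol | C=CCCO | starting material
2 | 4-methoxybenzyl chloride | COc1ccc(CCl)cc1 | starting material
3 | sodium but-3-en-1-olate | [Na+].[O-]CCC=C | intermediate
4 | 1-[(but-3-en-1-yloxy)methyl]-4-methoxybenzene | COc1ccc(COCCC=C)cc1 | intermediate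
5 | racemic 2-{2-[(4-methoxybenzyl)oxy]ethyl}oxirane | COc1ccc(COCCC2CO2)cc1 | intermediate
6 | epoxide A, (2S)-2-{2-[(4-methoxybenzyl)oxy]ethyl}oxirane | COc1ccc(COCC[C@H]2CO2)cc1 | intermediate
7 | (S)-citronellal | O=CC[C@@H](C)CCC=C(C)C | starting material
8 | 2-[(2S)-2,6-dimethylhept-5-en-1-yl]oxirane, both oxirane epimers | C[C@@H](CCC=C(C)C)CC1CO1 | intermediate
9 | epoxide B, (2S)-2-[(2S)-2,6-dimethylhept-5-en-1-yl]oxirane | C[C@@H](CCC=C(C)C)C[C@H]1CO1 | intermediate
10 | 1,3-dithiane | C1CSCSC1 | starting material
11 | 2-lithio-1,3-dithiane | [Li]C1SCCCS1 | intermediate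
12 | 2-(tert-butyldimethylsilyl)-1,3-dithiane | CC(C)(C)[Si](C)(C)C1SCCCS1 | intermediate
13 | 2-lithio-2-(tert-butyldimethylsilyl)-1,3-dithiane | CC(C)(C)[Si](C)(C)C1([Li])SCCCS1 | intermediate
14 | lithium (2S)-1-[2-(tert-butyldimethylsilyl)-1,3-dithian-2-yl]-4-(4-methoxybenzyloxy)butan-2-olate | COc1ccc(COCC[C@H](O[Li])CC2([Si](C)(C)C(C)(C)C)SCCCS2)cc1 | intermediate
15 | 2-lithio-2-[(2S)-2-(tert-butyldimethylsilyloxy)-4-(4-methoxybenzyloxy)butyl]-1,3-dithiane | COc1ccc(COCC[C@H](O[Si](C)(C)C(C)(C)C)CC2([Li])SCCCS2)cc1 | intermediate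
16 | (2S,4S)-1-{2-[(2S)-2-(tert-butyldimethylsilyloxy)-4-(4-methoxybenzyloxy)butyl]-1,3-dithian-2-yl}-4,8-dimethylnon-7-en-2-ol (C3–C14; C5 silyl ether, C9 alcohol) | COc1ccc(COCC[C@H](O[Si](C)(C)C(C)(C)C)CC2(SCCCS2)C[C@@H](O)C[C@@H](C)CCC=C(C)C)cc1 | intermediate
17 | C9 methanesulfonate of 16 | COc1ccc(COCC[C@H](O[Si](C)(C)C(C)(C)C)CC2(SCCCS2)C[C@@H](OS(C)(=O)=O)C[C@@H](C)CCC=C(C)C)cc1 | intermediate
18 | tetrabutylammonium C5 alkoxide of the desilylated C9 mesylate | COc1ccc(COCC[C@H]([O-])CC2(SCCCS2)C[C@@H](OS(C)(=O)=O)C[C@@H](C)CCC=C(C)C)cc1.CCCC[N+](CCCC)(CCCC)CCCC | intermediate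
19 | (8S,10R)-10-[(2S)-2,6-dimethylhept-5-en-1-yl]-8-[2-(4-methoxybenzyloxy)ethyl]-9-oxa-1,5-dithiaspiro[5.5]undecane (2,6-cis tetrahydropyran, C7 dithiane) | COc1ccc(COCC[C@H]2CC3(SCCCS3)C[C@@H](C[C@@H](C)CCC=C(C)C)O2)cc1 | intermediate
20 | (2S,6R)-6-[(2S)-2,6-dimethylhept-5-en-1-yl]-2-[2-(4-methoxybenzyloxy)ethyl]oxan-4-one | COc1ccc(COCC[C@H]2CC(=O)C[C@@H](C[C@@H](C)CCC=C(C)C)O2)cc1 | intermediate
21 | (2S,4S,6R)-6-[(2S)-2,6-dimethylhept-5-en-1-yl]-2-[2-(4-methoxybenzyloxy)ethyl]oxan-4-ol (all-cis) | COc1ccc(COCC[C@H]2C[C@@H](O)C[C@@H](C[C@@H](C)CCC=C(C)C)O2)cc1 | intermediate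
22 | C7 tert-butyldiphenylsilyl ether of 21 | COc1ccc(COCC[C@H]2C[C@@H](O[Si](c3ccccc3)(c3ccccc3)C(C)(C)C)C[C@@H](C[C@@H](C)CCC=C(C)C)O2)cc1 | intermediate
23 | C14,C15-diol from dihydroxylation of 22 (both C14 epimers) | COc1ccc(COCC[C@H]2C[C@@H](O[Si](c3ccccc3)(c3ccccc3)C(C)(C)C)C[C@@H](C[C@@H](C)CCC(O)C(C)(C)O)O2)cc1 | intermediate
24 | C14 aldehyde (C3 4-methoxybenzyl ether, C7 silyl ether) | COc1ccc(COCC[C@H]2C[C@@H](O[Si](c3ccccc3)(c3ccccc3)C(C)(C)C)C[C@@H](C[C@@H](C)CCC=O)O2)cc1 | intermediate
25 | C14 triethylsilyl enol ether of 24 (E/Z mixture) | COc1ccc(COCC[C@H]2C[C@@H](O[Si](c3ccccc3)(c3ccccc3)C(C)(C)C)C[C@@H](C[C@@H](C)CC=CO[Si](CC)(CC)CC)O2)cc1 | intermediate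
26 | (12E)-enal (C12=C13, C14 aldehyde) | COc1ccc(COCC[C@H]2C[C@@H](O[Si](c3ccccc3)(c3ccccc3)C(C)(C)C)C[C@@H](C[C@@H](C)/C=C/C=O)O2)cc1 | intermediate
27 | terminal (12E)-diene, C3 4-methoxybenzyl ether | COc1ccc(COCC[C@H]2C[C@@H](O[Si](c3ccccc3)(c3ccccc3)C(C)(C)C)C[C@@H](C[C@@H](C)/C=C/C=C)O2)cc1 | intermediate
28 | C3 primary alcohol of the diene tetrahydropyran | OCC[C@H]1C[C@@H](O[Si](c2ccccc2)(c2ccccc2)C(C)(C)C)C[C@@H](C[C@@H](C)/C=C/C=C)O1 | intermediate
29 | western aldehyde (C3 CHO, C7 silyl ether, C11 methyl, C12–C14 diene with extra terminal CH2) | O=CC[C@H]1C[C@@H](O[Si](c2ccccc2)(c2ccccc2)C(C)(C)C)C[C@@H](C[C@@H](C)/C=C/C=C)O1 | intermediate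
30 | (5R)-5-(hydroxymethyl)oxolan-2-one | OC[C@H]1CCC(=O)O1 | starting material
31 | (5R)-5-[(tert-butyldiphenylsilyloxy)methyl]oxolan-2-one | CC(C)(C)[Si](c1ccccc1)(c1ccccc1)OC[C@H]1CCC(=O)O1 | intermediate
32 | lithium enolate of 31 | CC(C)(C)[Si](c1ccccc1)(c1ccccc1)OC[C@H]1CC=C(O[Li])O1 | intermediate
33 | (3S,5R)-5-[(tert-butyldiphenylsilyloxy)methyl]-3-methyloxolan-2-one (trans) | CC(C)(C)[Si](c1ccccc1)(c1ccccc1)OC[C@H]1C[C@H](C)C(=O)O1 | intermediate
34 | lithium enolate of 33 | CC(C)(C)[Si](c1ccccc1)(c1ccccc1)OC[C@H]1CC(C)=C(O[Li])O1 | intermediate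
35 | (3R,5R)-5-[(tert-butyldiphenylsilyloxy)methyl]-3-methyloxolan-2-one (cis) | CC(C)(C)[Si](c1ccccc1)(c1ccccc1)OC[C@H]1C[C@@H](C)C(=O)O1 | intermediate
36 | tert-butyl{[(2R,4R)-4-methyl-5-methylideneoxolan-2-yl]methoxy}diphenylsilane | CC(C)(C)[Si](c1ccccc1)(c1ccccc1)OC[C@H]1C[C@@H](C)C(=C)O1 | intermediate
37 | B-alkyl-9-borabicyclo[3.3.1]nonane from hydroboration of 36 (boron on C16, all-cis ring) | CC(C)(C)[Si](c1ccccc1)(c1ccccc1)OC[C@H]1C[C@@H](C)[C@@H](CB2C3CCCC2CCC3)O1 | intermediate
38 | tert-butyl{[(2R,4R,5R)-4-methyl-5-(prop-2-en-1-yl)oxolan-2-yl]methoxy}diphenylsilane | CC(C)(C)[Si](c1ccccc1)(c1ccccc1)OC[C@H]1C[C@@H](C)[C@@H](CC=C)O1 | intermediate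
39 | [(2R,4R,5R)-4-methyl-5-(prop-2-en-1-yl)oxolan-2-yl]methanol | OC[C@H]1C[C@@H](C)[C@@H](CC=C)O1 | intermediate
40 | (2R,4R,5R)-4-methyl-5-(prop-2-en-1-yl)oxolane-2-carbaldehyde | O=C[C@H]1C[C@@H](C)[C@@H](CC=C)O1 | intermediate
41 | 2,3-O-isopropylidene-D-erythronolactone, (3aR,6aR)-2,2-dimethyldihydrofuro[3,4-d][1,3]dioxol-4(3aH)-one | O=C1OC[C@H]2OC(C)(C)O[C@@H]12 | starting material
42 | 1-deoxy-3,4-O-isopropylidene-D-erythro-pent-2-ulofuranose (both anomers) | CC1(O)OC[C@H]2OC(C)(C)O[C@@H]12 | intermediate
43 | 1-[(4R,5R)-5-{[tert-butyl(dimethyl)silyloxy]methyl}-2,2-dimethyl-1,3-dioxolan-4-yl]ethan-1-one | CC(=O)[C@@H]1OC(C)(C)O[C@@H]1CO[Si](C)(C)C(C)(C)C | intermediate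
44 | trimethylsilyl enol ether of 43 (terminal alkene) | C=C(O[Si](C)(C)C)[C@@H]1OC(C)(C)O[C@@H]1CO[Si](C)(C)C(C)(C)C | intermediate
45 | β-hydroxy ketone (C21 R carbinol, C23 ketone, cis dioxolane, C1 silyl ether) | C=CC[C@H]1O[C@H](C[C@H]1C)[C@H](O)CC(=O)[C@@H]2OC(C)(C)O[C@@H]2CO[Si](C)(C)C(C)(C)C | intermediate
46 | 1,3-anti diol (C21 and C23 carbinols, C1 silyl ether) | C=CC[C@H]1O[C@H](C[C@H]1C)[C@H](O)C[C@@H](O)[C@@H]2OC(C)(C)O[C@@H]2CO[Si](C)(C)C(C)(C)C | intermediate
47 | triol (C1, C21 and C23 hydroxyls) | C=CC[C@H]1O[C@H](C[C@H]1C)[C@H](O)C[C@@H](O)[C@@H]2OC(C)(C)O[C@@H]2CO | intermediate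
48 | hydroxy aldehyde (C1 CHO) | C=CC[C@H]1O[C@H](C[C@H]1C)[C@H](O)C[C@@H](O)[C@@H]2OC(C)(C)O[C@@H]2C=O | intermediate
49 | lactol (C1 hemiacetal with the C23 oxygen, both anomers) | C=CC[C@H]1O[C@H](C[C@H]1C)[C@H](O)C[C@H]2OC(O)[C@H]3OC(C)(C)O[C@@H]23 | intermediate
50 | hydroxy lactone (C21 hydroxyl, C2/C24 acetonide) | C=CC[C@H]1O[C@H](C[C@H]1C)[C@H](O)C[C@H]2OC(=O)[C@H]3OC(C)(C)O[C@@H]23 | intermediate
51 | (3aS,6R,6aS)-6-{(2R)-2-(tert-butyldiphenylsilyloxy)-2-[(2R,4R,5R)-4-methyl-5-(prop-2-en-1-yl)oxolan-2-yl]ethyl}-2,2-dimethyldihydrofuro[3,4-d][1,3]dioxol-4(3aH)-one | C=CC[C@H]1O[C@H](C[C@H]1C)[C@H](O[Si](c2ccccc2)(c2ccccc2)C(C)(C)C)C[C@H]2OC(=O)[C@H]3OC(C)(C)O[C@@H]23 | intermediate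
52 | lithium enolate of 51 | C=CC[C@H]1O[C@H](C[C@H]1C)[C@H](O[Si](c2ccccc2)(c2ccccc2)C(C)(C)C)C[C@H]2OC(O[Li])=C3OC(C)(C)O[C@@H]23 | intermediate
53 | aldol adduct (C2–C3 bond, C3 on the face opposite the acetonide, both C3 carbinol epimers) | C=CC[C@H]1O[C@H](C[C@H]1C)[C@H](O[Si](c2ccccc2)(c2ccccc2)C(C)(C)C)C[C@H]2OC(=O)[C@@]3(C(O)C[C@H]4C[C@@H](O[Si](c5ccccc5)(c5ccccc5)C(C)(C)C)C[C@@H](C[C@@H](C)/C=C/C=C)O4)OC(C)(C)O[C@@H]23 | intermediate
54 | C3 ketone | C=CC[C@H]1O[C@H](C[C@H]1C)[C@H](O[Si](c2ccccc2)(c2ccccc2)C(C)(C)C)C[C@H]2OC(=O)[C@@]3(C(=O)C[C@H]4C[C@@H](O[Si](c5ccccc5)(c5ccccc5)C(C)(C)C)C[C@@H](C[C@@H](C)/C=C/C=C)O4)OC(C)(C)O[C@@H]23 | intermediate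
55 | (3R)-alcohol, C2/C24 acetonide | C=CC[C@H]1O[C@H](C[C@H]1C)[C@H](O[Si](c2ccccc2)(c2ccccc2)C(C)(C)C)C[C@H]2OC(=O)[C@@]3([C@H](O)C[C@H]4C[C@@H](O[Si](c5ccccc5)(c5ccccc5)C(C)(C)C)C[C@@H](C[C@@H](C)/C=C/C=C)O4)OC(C)(C)O[C@@H]23 | intermediate
56 | triol (C2, C3 and C24 hydroxyls; C7 and C21 silyl ethers) | C=CC[C@H]1O[C@H](C[C@H]1C)[C@H](O[Si](c2ccccc2)(c2ccccc2)C(C)(C)C)C[C@H]2OC(=O)[C@@]([C@H](O)C[C@H]4C[C@@H](O[Si](c5ccccc5)(c5ccccc5)C(C)(C)C)C[C@@H](C[C@@H](C)/C=C/C=C)O4)(O)[C@H]2O | intermediate
57 | seco 3,24-dibutanoate (free C2 hydroxyl) | C=CC[C@H]1O[C@H](C[C@H]1C)[C@H](O[Si](c2ccccc2)(c2ccccc2)C(C)(C)C)C[C@H]2OC(=O)[C@@]([C@H](OC(=O)CCC)C[C@H]4C[C@@H](O[Si](c5ccccc5)(c5ccccc5)C(C)(C)C)C[C@@H](C[C@@H](C)/C=C/C=C)O4)(O)[C@H]2OC(=O)CCC | intermediate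
58 | macrocycle with C7 and C21 tert-butyldiphenylsilyl ethers | CCCC(=O)O[C@@H]1C[C@H]2C[C@@H](O[Si](c3ccccc3)(c3ccccc3)C(C)(C)C)C[C@@H](C[C@@H](C)/C=C/C=C/C[C@H]3O[C@H](C[C@H]3C)[C@H](O[Si](c4ccccc4)(c4ccccc4)C(C)(C)C)C[C@H]3OC(=O)[C@@]1(O)[C@H]3OC(=O)CCC)O2 | intermediate
59 | CNP0255197.4 | CCCC(=O)O[C@@H]1C[C@H]2C[C@@H](O)C[C@@H](C[C@@H](C)/C=C/C=C/C[C@H]3O[C@H](C[C@H]3C)[C@H](O)C[C@H]3OC(=O)[C@@]1(O)[C@H]3OC(=O)CCC)O2 | target

## Step count and risk

Total step count: 40. Longest linear sequence: 22 steps (steps 1–3, 7–18 and 34–40).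

Step 7 (key step). The likely failure is loss of the solvent gate: a partial Brook shift before all of epoxide 6 is consumed would let the new anion open a second molecule of 6, and slow opening of the less reactive epoxide 9 would let the anion 15 be quenched by proton transfer. Fallback: the same bonds are made in two separate Corey–Seebach alkylations. This sets out from 10 and 6: lithiated 10 opens 6 to the dithiane alcohol F1, silylation gives the silyl ether F2, and a second lithiation (t-BuLi, HMPA/THF) followed by epoxide 9 returns to the route at 16.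

Step 9. The alkoxide can act as a base, with E2 loss of the secondary mesylate toward C8 or C10 competing with ring closure. Fallback: the ring is closed by reductive etherification in place of displacement. This sets out from 16, which is oxidised (Dess–Martin periodinane) to the C9 ketone F3; Et3SiH with BiBr3 in MeCN then forms the cyclic oxocarbenium ion from the C5 silyl ether and reduces it by axial hydride delivery to the 2,6-cis ring, returning at 19. In this variant the C9 configuration of epoxide 9 no longer matters.

Step 23. The exocyclic enol ether may isomerise into the ring before hydroboration, the β-alkoxy borane may eliminate, or face selection at C17 may be incomplete.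

Step 34. The enolate 52 may expel the C24 oxygen on warming, or may deprotonate the enolisable aldehyde 29 in place of adding to it. Fallback: the nucleophile is changed to a neutral silyl ketene acetal. This sets out from 51, which is converted (LiN(iPr)2, TMSCl, −78 °C) to the ketene acetal F4; a Mukaiyama aldol with 29 under BF3·OEt2 at −78 °C returns to the route at 53 after work-up.

Step 36. Reagent control may be eroded by substrate bias, since the lactone carbonyl and the acetonide oxygen next to the ketone can bind boron and change which face is presented. Fallback: the reduction is directed by the substrate. This sets out from 54, whose acetonide is hydrolysed first (TFA/H2O) to the dihydroxy ketone F5; a Narasaka–Prasad reduction (Et2BOMe, NaBH4, THF/MeOH, −78 °C) through the boron chelate of the C24 hydroxyl gives the 1,3-syn relationship between O24 and O3 that the target has, returning at 56.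

Step 39. The ruthenium carbene may attack the internal C12=C13 alkene (ring contraction with loss of a C2 fragment), the new alkene may form as an E/Z mixture, or the substrate may oligomerise. Fallback: the ring is closed on a more rigid substrate without free hydroxyl or esters. This sets out from 55, which is cyclised under the same catalyst to the macrocyclic acetonide F6; hydrolysis gives the macrocyclic triol F7, and butanoylation as in step 38 returns to the route at 58.

## Further compounds

F1 | step 7 | (2S)-1-(1,3-dithian-2-yl)-4-(4-methoxybenzyloxy)butan-2-ol | COc1ccc(COCC[C@H](O)CC2SCCCS2)cc1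
F2 | step 7 | tert-butyldimethylsilyl ether of F1 | COc1ccc(COCC[C@H](O[Si](C)(C)C(C)(C)C)CC2SCCCS2)cc1
F3 | step 9 | C9 ketone from oxidation of 16 | COc1ccc(COCC[C@H](O[Si](C)(C)C(C)(C)C)CC2(SCCCS2)CC(=O)C[C@@H](C)CCC=C(C)C)cc1
F4 | step 34 | trimethylsilyl ketene acetal of 51 | C=CC[C@H]1O[C@H](C[C@H]1C)[C@H](O[Si](c2ccccc2)(c2ccccc2)C(C)(C)C)C[C@H]2OC(O[Si](C)(C)C)=C3OC(C)(C)O[C@@H]23
F5 | step 36 | C3 ketone with free C2 and C24 hydroxyls | C=CC[C@H]1O[C@H](C[C@H]1C)[C@H](O[Si](c2ccccc2)(c2ccccc2)C(C)(C)C)C[C@H]2OC(=O)[C@@](C(=O)C[C@H]4C[C@@H](O[Si](c5ccccc5)(c5ccccc5)C(C)(C)C)C[C@@H](C[C@@H](C)/C=C/C=C)O4)(O)[C@H]2O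
F6 | step 39 | macrocyclic C2/C24 acetonide with free C3 hydroxyl | O[C@@H]1C[C@H]2C[C@@H](O[Si](c3ccccc3)(c3ccccc3)C(C)(C)C)C[C@@H](C[C@@H](C)/C=C/C=C/C[C@H]3O[C@H](C[C@H]3C)[C@H](O[Si](c4ccccc4)(c4ccccc4)C(C)(C)C)C[C@H]3OC(=O)[C@@]1(OC(C)(C)O4)[C@H]34)O2
F7 | step 39 | macrocyclic triol (C2, C3 and C24 hydroxyls) | O[C@@H]1C[C@H]2C[C@@H](O[Si](c3ccccc3)(c3ccccc3)C(C)(C)C)C[C@@H](C[C@@H](C)/C=C/C=C/C[C@H]3O[C@H](C[C@H]3C)[C@H](O[Si](c4ccccc4)(c4ccccc4)C(C)(C)C)C[C@H]3OC(=O)[C@@]1(O)[C@H]3O)O2
A1 | alternative 1 | macrocyclic 1,3-enyne (C7 and C21 tert-butyldimethylsilyl ethers, C2 triethylsilyl ether) | CCCC(=O)O[C@@H]1C[C@H]2C[C@@H](O[Si](C)(C)C(C)(C)C)C[C@@H](C[C@@H](C)/C=C/C#CC[C@H]3O[C@H](C[C@H]3C)[C@H](O[Si](C)(C)C(C)(C)C)C[C@H]3OC(=O)[C@@]1(O[Si](CC)(CC)CC)[C@H]3OC(=O)CCC)O2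
A2 | alternative 1 | (4-methoxybenzylidyne)tris(triphenylsilanolato)molybdenum | COc1ccc(cc1)C#[Mo](O[Si](c1ccccc1)(c1ccccc1)c1ccccc1)(O[Si](c1ccccc1)(c1ccccc1)c1ccccc1)O[Si](c1ccccc1)(c1ccccc1)c1ccccc1
A3 | alternative 2 | all-cis tetrahydrofuran acetic acid (C15–C24 with C21 benzyl ether) | OC(=O)C[C@H]1O[C@H](C[C@H]1C)[C@H](OCc2ccccc2)CC=C
A4 | alternative 2 | triethylsilyl trifluoromethanesulfonate | CC[Si](CC)(CC)OS(=O)(=O)C(F)(F)F
A5 | alternative 2 | triethylsilane | CC[SiH](CC)CC
A6 | alternative 3 | macrocyclic C7 trifluoroacetate (C21 tert-butyldiphenylsilyl ether) | CCCC(=O)O[C@@H]1C[C@H]2C[C@@H](OC(=O)C(F)(F)F)C[C@@H](C[C@@H](C)/C=C/C=C/C[C@H]3O[C@H](C[C@H]3C)[C@H](O[Si](c4ccccc4)(c4ccccc4)C(C)(C)C)C[C@H]3OC(=O)[C@@]1(O)[C@H]3OC(=O)CCC)O2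
A7 | alternative 3 | trifluoroacetic acid | OC(=O)C(F)(F)F
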